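**Retrosynthetic overview**
- Ring numbering: C1 carries the ester, C2 the OH, C4 the OMe, C6 the icosyl chain. Target ⇒ methyl 2-icosyl-4,6-dimethoxybenzoate, by chelation-controlled BCl3 cleavage of the methyl ether at C2, the one beside the ester.
- That ester ⇒ one-flask aryne three-component coupling: icosyllithium adds to 3,5-dimethoxybenzyne (ring C6–CH2 bond), and ClCO2Me traps the resulting aryllithium (ring C1–CO2Me bond).
- Enabling feature: on the benzene ring the chain-bearing C6 and the ester-bearing C1 are neighbours, and C2 beside C1 carries oxygen (the C4 oxygen is meta to C6). This is the pattern a nucleophile and an electrophile leave on an aryne whose triple bond C1–C6 is flanked by the C2 oxygen.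
- The aryne comes from 1-fluoro-3,5-dimethoxybenzene by ortho-lithiation and loss of LiF; icosyllithium comes from 1-bromoicosane. No ring is formed (the benzene ring is bought) and the target has no stereocentre.

Key step: step 2

Remark: 1-bromoicosane and 1-fluoro-3,5-dimethoxybenzene are taken as purchasable, and icosyllithium 2 is handled as a titrated stock solution in ether and counted as an isolated compound.

Step 1
Reactants: 1 1-bromoicosane
Product: 2 icosyllithium (titrated solution in Et2O)
Conditions: Li granules (2.4 equiv, 0.5% Na), Et2O, 0–10 °C, argon, slow addition of 1; filtered, titrated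
Reagents that add atoms: lithium metal, [Li]
Why: Reductive lithiation of a primary alkyl bromide by lithium metal in ether is the standard route to primary alkyllithiums, and slow addition at low temperature should keep Wurtz coupling of 2 with unreacted 1 down; no stereocentre is involved.

Step 2
Reactants: 3 1-fluoro-3,5-dimethoxybenzene; 2 icosyllithium (2.3 equiv)
Product: 7 methyl 2-icosyl-4,6-dimethoxybenzoate, via fluoroaryllithium 4 (not isolated), via 3,5-dimethoxybenzyne 5 (not isolated), via icosylaryllithium 6 (not isolated)
Conditions: 2 (2.3 equiv), Et2O, rt → reflux, slow addition of 3; then cannulation into ClCO2Me (4 equiv), THF, −78 °C → rt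
Reagents that add atoms: methyl chloroformate, COC(=O)Cl
Why: Icosyllithium should first remove the ring hydrogen of 3 that lies between fluorine and a methoxy group, and aryllithium 4 then loses LiF on warming to give 3,5-dimethoxybenzyne 5; a second equivalent of icosyllithium adds across the strained triple bond (carbolithiation) to give aryllithium 6, which is C-acylated by methyl chloroformate. The closest known reaction type is the addition of alkyllithiums to methoxybenzynes generated from fluoroanisoles, followed by trapping of the ortho-methoxy aryllithium with a carbon electrophile such as CO2 (aryne three-component coupling). No ring is closed and no stereocentre is formed. The step needs regioselective addition, alkyl to the aryne carbon remote from the flanking methoxy group and lithium to the carbon beside it; the methoxy group on the ring carbon next to the triple bond secures this, because its inductive pull distorts the aryne so that the remote carbon is the more electrophilic terminus and the carbanion develops ortho to oxygen, where it is stabilised inductively and by O–Li coordination, while the second methoxy group is meta to the attacked carbon and does not oppose. Over-addition in the trapping should be held back by the two ortho substituents of ester 7 and by adding 6 to excess ClCO2Me at −78 °C.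

Step 3
Reactants: 7 methyl 2-icosyl-4,6-dimethoxybenzoate
Product: 9 methyl 2-hydroxy-6-icosyl-4-methoxybenzoate (target), via aryloxydichloroborane 8 (not isolated)
Conditions: BCl3 (1.5 equiv, 1 M in CH2Cl2), CH2Cl2, −78 → 0 °C; then H2O
Reagents that add atoms: none
Why: Chelation-controlled O-demethylation with BCl3: the Lewis acid binds the ester carbonyl oxygen together with the neighbouring methoxy oxygen in a six-membered chelate, so chloride should attack only that O-methyl group (SN2 at carbon) to give 8, which water hydrolyses to the hydrogen-bonded phenol, while the para methoxy group and the hindered methyl ester stay untouched; no stereocentre is involved.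

**Compound list**
1 | 1-bromoicosane | CCCCCCCCCCCCCCCCCCCCBr | starting material
2 | icosyllithium | [Li]CCCCCCCCCCCCCCCCCCCC | intermediate
3 | 1-fluoro-3,5-dimethoxybenzene | COc1cc(F)cc(OC)c1 | starting material
4 | (2-fluoro-4,6-dimethoxyphenyl)lithium | [Li]c1c(F)cc(OC)cc1OC | intermediate
5 | 3,5-dimethoxybenzyne (1,2-didehydro-3,5-dimethoxybenzene) | COC1=CC(OC)=CC#C1 | intermediate
6 | (2-icosyl-4,6-dimethoxyphenyl)lithium | [Li]c1c(CCCCCCCCCCCCCCCCCCCC)cc(OC)cc1OC | intermediate
7 | methyl 2-icosyl-4,6-dimethoxybenzoate | CCCCCCCCCCCCCCCCCCCCc1cc(OC)cc(OC)c1C(=O)OC | intermediate
8 | methyl 2-[(dichloroboranyl)oxy]-6-icosyl-4-methoxybenzoate | CCCCCCCCCCCCCCCCCCCCc1cc(OC)cc(OB(Cl)Cl)c1C(=O)OC | intermediate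
9 | methyl 2-hydroxy-6-icosyl-4-methoxybenzoate | CCCCCCCCCCCCCCCCCCCCc1cc(OC)cc(O)c1C(=O)OC | target

Total step count: 3. Longest linear sequence: 3 steps (1 → 2 → 7 → 9).

**Steps most likely to fail**

Step 2. Three processes may cut the yield: deprotonation of 3 at the ring position between the two methoxy groups, which gives an anion that cannot lose fluoride; proton capture by aryllithium 6 from the ether before acylation; and addition of 6 to further aryne. The fallback gives up the aryne and forms the same ring–chain bond by cross-coupling; it sets out from 1 and comes back to the route at 6. Compound 1 would be converted with Zn dust (cat. I2, DMA, 80 °C) into icosylzinc bromide F1. A Negishi coupling (Pd(OAc)2, SPhos, THF/DMA, 50 °C) of this reagent with the purchased aryl bromide 1-bromo-3,5-dimethoxybenzene F2 should give 1-icosyl-3,5-dimethoxybenzene F3. NBS (1.0 equiv, MeCN, 0 °C) should brominate F3 ortho to the chain and para to a methoxy group, the usual site for 5-alkylresorcinol dimethyl ethers, to give 2-bromo-1-icosyl-3,5-dimethoxybenzene F4. Bromine–lithium exchange on F4 (n-BuLi, THF/Et2O, −78 °C) would then deliver 6 regiospecifically, and trapping with ClCO2Me as in step 2 would give 7.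

Step 1. Wurtz coupling of the alkyllithium with unreacted bromide and stalling of the metal surface may occur, made worse by the low solubility of the C20 bromide in cold ether. The fallback replaces reductive metalation by halogen–lithium exchange; it sets out from 1 and comes back at 2. A Finkelstein reaction of 1 (NaI, acetone, reflux) would give 1-iodoicosane F5. Treatment of F5 with t-BuLi (2.1 equiv, pentane/Et2O, −78 °C → rt) should give 2 free of Wurtz products, the second equivalent of t-BuLi destroying the tert-butyl iodide formed in the exchange.

Step 3. Demethylation may spread to the para methoxy group, or the Lewis acid may cleave the methyl ester, if the chelate does not form cleanly. The fallback removes both ether methyl groups and puts one back selectively; it sets out from 7 and comes back at 9. BBr3 (3 equiv, CH2Cl2, −78 → 0 °C) would convert 7 into methyl 2,4-dihydroxy-6-icosylbenzoate F6. MeI (1.05 equiv) with K2CO3 in acetone at rt should then methylate only the para hydroxyl of F6 to give 9, because the ortho hydroxyl is tied up in a hydrogen bond to the ester carbonyl.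

**Further compounds**
F1 | step 2 | icosylzinc bromide | Br[Zn]CCCCCCCCCCCCCCCCCCCC
F2 | step 2 | 1-bromo-3,5-dimethoxybenzene | COc1cc(Br)cc(OC)c1
F3 | step 2 | 1-icosyl-3,5-dimethoxybenzene | CCCCCCCCCCCCCCCCCCCCc1cc(OC)cc(OC)c1
F4 | step 2 | 2-bromo-1-icosyl-3,5-dimethoxybenzene | CCCCCCCCCCCCCCCCCCCCc1cc(OC)cc(OC)c1Br
F5 | step 1 | 1-iodoicosane | CCCCCCCCCCCCCCCCCCCCI
F6 | step 3 | methyl 2,4-dihydroxy-6-icosylbenzoate | CCCCCCCCCCCCCCCCCCCCc1cc(O)cc(O)c1C(=O)OC
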